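**Assumption:** Schweizer's reagent, paraformaldehyde, DMF/POCl3, MOMCl, mCPBA and I2 are treated as reagents. The target is (6aR,11aR), the cis-fused pterocarpan. Nothing here has been run; all selectivities are predictions.

## Retrosynthetic overview

1. Disconnect C6a–C6b and C11a–O11 together: a Pd-catalysed enantioselective oxyarylation of a 2H-chromene with an o-iodophenol closes the dihydrofuran ring last and sets both stereocentres.
2. Chromene partner 7 (A ring plus both pyran rings): resorcinol → dimethylchromanone → dimethylchromene → ortho-formylation → Schweizer annulation.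
3. Iodophenol partner 17 (fully substituted D ring): resorcinol → 2,4-bis(MOMO)phenol → propargyl ether/Claisen chromene → C7 prenylation → C5 iodination → MOM removal.
4. Ring order: each dimethylpyran ring is built within its own fragment, the unsubstituted pyran ring (ring B) is closed in fragment 7, and the dihydrofuran (ring C) is formed in the final coupling.

## Route

### Fragment A: chromene partner 7

**Step 1**
Reactants: 1 resorcinol; 2 3-methylbut-2-enoic acid
Product: 3 7-hydroxy-2,2-dimethylchroman-4-one
Conditions: MeSO3H, P2O5 (Eaton's reagent), 70 °C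
Reagents that add atoms: none
Why: Friedel–Crafts acylation at C4 of resorcinol followed by intramolecular oxa-Michael closure gives the chromanone regioselectively.

**Step 2**
Reactants: 3 7-hydroxy-2,2-dimethylchroman-4-one
Product: 4 (±)-2,2-dimethylchromane-4,7-diol
Conditions: NaBH4 (excess), THF/MeOH, 0 °C → rt
Reagents that add atoms: none
Why: Hydride reduction of the aryl ketone; the new carbinol centre is removed in the next step, so its configuration is irrelevant.

**Step 3**
Reactants: 4 (±)-2,2-dimethylchromane-4,7-diol
Product: 5 2,2-dimethyl-2H-chromen-7-ol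
Conditions: p-TsOH·H2O (5 mol %), toluene, 70 °C, short reaction time
Reagents that add atoms: none
Why: Acid-catalysed E1 dehydration of a p-hydroxybenzylic alcohol (via a quinone-methide-like cation) gives the conjugated chromene.

**Step 4**
Reactants: 5 2,2-dimethyl-2H-chromen-7-ol
Product: 6 7-hydroxy-2,2-dimethyl-2H-chromene-6-carbaldehyde
Conditions: (CH2O)n, MgCl2, Et3N, MeCN, reflux
Reagents that add atoms: paraformaldehyde, C=O
Why: Magnesium-phenoxide-directed ortho-formylation (Casnati–Skattebøl) goes to the less hindered ortho carbon C6 and not to C8, which sits between two oxygens.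

**Step 5**
Reactants: 6 7-hydroxy-2,2-dimethyl-2H-chromene-6-carbaldehyde
Product: 7 2,2-dimethyl-2H,8H-pyrano[3,2-g]chromene (linear benzodipyran: one 2,2-dimethyl-2H-pyran ring and one unsubstituted 2H-pyran ring on the same benzene)
Conditions: NaH, DMF, 0 °C; then vinyltriphenylphosphonium bromide, 70 °C
Reagents that add atoms: vinyltriphenylphosphonium bromide, C=C[P+](c1ccccc1)(c1ccccc1)c1ccccc1.[Br-]
Why: Schweizer chromene synthesis: phenoxide conjugate addition to the vinylphosphonium salt gives an ylide that closes by intramolecular Wittig olefination onto the ortho aldehyde.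

### Fragment D: iodophenol partner 17

**Step 6**
Reactants: 1 resorcinol
Product: 8 2,4-dihydroxybenzaldehyde
Conditions: POCl3, DMF, MeCN, −15 °C → rt; then H2O, 50 °C
Reagents that add atoms: DMF, CN(C)C=O (formyl carbon); water, O (formyl oxygen)
Why: Vilsmeier–Haack formylation occurs at C4 of resorcinol, para to one OH and ortho to the other.

**Step 7**
Reactants: 8 2,4-dihydroxybenzaldehyde
Product: 9 2,4-bis(methoxymethoxy)benzaldehyde
Conditions: NaH, MOMCl, DMF, 0 °C → rt
Reagents that add atoms: MOMCl, COCCl
Why: Double Williamson etherification; NaH is used so that the hydrogen-bonded 2-OH is also alkylated.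

**Step 8**
Reactants: 9 2,4-bis(methoxymethoxy)benzaldehyde
Product: 10 2,4-bis(methoxymethoxy)phenol
Conditions: mCPBA, NaHCO3, CH2Cl2, 0 °C → rt; then K2CO3, MeOH, rt
Reagents that add atoms: mCPBA, OOC(=O)c1cccc(Cl)c1
Why: Baeyer–Villiger (Dakin-type) oxidation with aryl migration of the electron-rich ring gives the aryl formate, which is methanolysed to the phenol; no alkene is present yet.

**Step 9**
Reactants: 10 2,4-bis(methoxymethoxy)phenol; 11 3-chloro-3-methylbut-1-yne
Product: 12 2,4-bis(methoxymethoxy)-1-[(2-methylbut-3-yn-2-yl)oxy]benzene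
Conditions: DBU, CuCl2·2H2O (1 mol %), MeCN, 0 °C → rt
Reagents that add atoms: none
Why: Copper-catalysed O-alkylation of the phenol with the tertiary propargylic chloride gives the 1,1-dimethylpropargyl ether.

**Step 10**
Reactants: 12 2,4-bis(methoxymethoxy)-1-[(2-methylbut-3-yn-2-yl)oxy]benzene
Product: 13 6,8-bis(methoxymethoxy)-2,2-dimethyl-2H-chromene
Conditions: N,N-diethylaniline, 185 °C, Ar
Reagents that add atoms: none
Why: Aryl propargyl Claisen rearrangement, [1,5]-H shift and oxa-6π electrocyclisation; only one ortho carbon is free, so the chromene regiochemistry is fixed.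

**Step 11**
Reactants: 13 6,8-bis(methoxymethoxy)-2,2-dimethyl-2H-chromene; 14 prenyl bromide (1-bromo-3-methylbut-2-ene)
Product: 15 6,8-bis(methoxymethoxy)-2,2-dimethyl-7-(3-methylbut-2-en-1-yl)-2H-chromene
Conditions: n-BuLi, THF, 0 °C; CuBr·SMe2; then 14, −78 °C → rt
Reagents that add atoms: none
Why: Directed ortho-metalation at C7, the position activated by both flanking OMOM groups, followed by copper-mediated SN2 allylation gives the linear prenyl group.

**Step 12**
Reactants: 15 6,8-bis(methoxymethoxy)-2,2-dimethyl-7-(3-methylbut-2-en-1-yl)-2H-chromene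
Product: 16 5-iodo-6,8-bis(methoxymethoxy)-2,2-dimethyl-7-(3-methylbut-2-en-1-yl)-2H-chromene
Conditions: n-BuLi, TMEDA, THF, −40 → 0 °C; then I2, −78 °C
Reagents that add atoms: iodine, II
Why: MOM-directed ortho-lithiation at the only remaining ring C–H (C5) and iodine quench; lateral metalation of the prenyl CH2 should be disfavoured because its two ortho substituents keep the C–H bonds out of alignment with the arene π-system.

**Step 13**
Reactants: 16 5-iodo-6,8-bis(methoxymethoxy)-2,2-dimethyl-7-(3-methylbut-2-en-1-yl)-2H-chromene
Product: 17 5-iodo-2,2-dimethyl-7-(3-methylbut-2-en-1-yl)-2H-chromene-6,8-diol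
Conditions: 3 M aq. HCl, MeOH/THF, 40 °C, degassed, dark; use immediately
Reagents that add atoms: none
Why: Mild acetal hydrolysis removes both MOM groups under conditions routinely tolerated by o-prenylphenols and 2,2-dimethylchromenes.

### Coupling

**Step 14**
Reactants: 7 2,2-dimethyl-2H,8H-pyrano[3,2-g]chromene (2 equiv); 17 5-iodo-2,2-dimethyl-7-(3-methylbut-2-en-1-yl)-2H-chromene-6,8-diol
Product: 18 Lespecyrtin E4, (6aR,11aR)
Conditions: Pd2(dba)3·CHCl3 (5 mol %), (S)-t-Bu-PHOX (12 mol %), Ag2CO3 (1.5 equiv), acetone/1,4-dioxane, 55 °C, Ar, dark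
Reagents that add atoms: none
Why: Proposed new method: a catalyst-controlled enantioselective version of the racemic Pd oxyarylation (Heck-type [3+2] heteroannulation) of 2H-chromenes with o-iodophenols, applied to a hexasubstituted, unprotected iodophenol. Ag(I) removes iodide after oxidative addition, so a cationic (P,N)Pd–aryl binds the unhindered C6=C7 alkene of 7; the 2,2-dimethylchromene and prenyl alkenes are shielded by quaternary carbon or trisubstitution. The oxazoline tert-butyl group selects the alkene face in the enantio-determining syn-carbopalladation (aryl to C7, which becomes C6a; Pd to benzylic C6, which becomes C11a). The only β-hydrogen is anti to Pd, so the benzylic Pd(II) is captured by the ortho phenoxide through a six-membered oxapalladacycle and C–O reductive elimination with retention. The cis ring fusion is therefore enforced and C11a follows C6a; the second phenol (C9-OH, para to the C–Pd carbon) cannot cyclise. Closest known chemistry: the racemic Pd(OAc)2/Ag2CO3 oxyarylation of chromenes, cationic-pathway asymmetric intermolecular Heck arylation of cyclic alkenes, and enantioselective Pd heteroannulation of o-iodophenols with 1,3-dienes. The sense of induction cannot be predicted; the ligand antipode that gives (6aR,11aR) is fixed by comparing rotation/ECD with the natural product.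

## Compound list

1 | resorcinol | Oc1cccc(O)c1 | starting material
2 | 3-methylbut-2-enoic acid | CC(C)=CC(=O)O | starting material
3 | 7-hydroxy-2,2-dimethylchroman-4-one | CC1(C)CC(=O)c2ccc(O)cc2O1 | intermediate
4 | (±)-2,2-dimethylchromane-4,7-diol | CC1(C)CC(O)c2ccc(O)cc2O1 | intermediate
5 | 2,2-dimethyl-2H-chromen-7-ol | CC1(C)C=Cc2ccc(O)cc2O1 | intermediate
6 | 7-hydroxy-2,2-dimethyl-2H-chromene-6-carbaldehyde | CC1(C)C=Cc2cc(C=O)c(O)cc2O1 | intermediate
7 | 2,2-dimethyl-2H,8H-pyrano[3,2-g]chromene | CC1(C)C=Cc2cc3C=CCOc3cc2O1 | intermediate
8 | 2,4-dihydroxybenzaldehyde | O=Cc1ccc(O)cc1O | intermediate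
9 | 2,4-bis(methoxymethoxy)benzaldehyde | COCOc1ccc(C=O)c(OCOC)c1 | intermediate
10 | 2,4-bis(methoxymethoxy)phenol | COCOc1ccc(O)c(OCOC)c1 | intermediate
11 | 3-chloro-3-methylbut-1-yne | C#CC(C)(C)Cl | starting material
12 | 2,4-bis(methoxymethoxy)-1-[(2-methylbut-3-yn-2-yl)oxy]benzene | C#CC(C)(C)Oc1ccc(OCOC)cc1OCOC | intermediate
13 | 6,8-bis(methoxymethoxy)-2,2-dimethyl-2H-chromene | CC1(C)C=Cc2cc(OCOC)cc(OCOC)c2O1 | intermediate
14 | prenyl bromide (1-bromo-3-methylbut-2-ene) | CC(C)=CCBr | starting material
15 | 6,8-bis(methoxymethoxy)-2,2-dimethyl-7-(3-methylbut-2-en-1-yl)-2H-chromene | CC1(C)C=Cc2cc(OCOC)c(CC=C(C)C)c(OCOC)c2O1 | intermediate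
16 | 5-iodo-6,8-bis(methoxymethoxy)-2,2-dimethyl-7-(3-methylbut-2-en-1-yl)-2H-chromene | CC1(C)C=Cc2c(I)c(OCOC)c(CC=C(C)C)c(OCOC)c2O1 | intermediate
17 | 5-iodo-2,2-dimethyl-7-(3-methylbut-2-en-1-yl)-2H-chromene-6,8-diol | CC1(C)C=Cc2c(I)c(O)c(CC=C(C)C)c(O)c2O1 | intermediate
18 | Lespecyrtin E4, (6aR,11aR) | CC(C)=CCc1c(O)c2c(c3c1O[C@H]1c4cc5c(cc4OC[C@@H]31)OC(C)(C)C=C5)C=CC(C)(C)O2 | target

## Totals

Total step count: 14 (5 for fragment 7, 8 for fragment 17, 1 coupling).
Longest linear sequence: 9 steps (steps 6–14), which is 64% of the total.

## Three steps most likely to fail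

1. **Step 14 (proposed new enantioselective oxyarylation).** Risks are low ee, hydrodeiodination of the hindered aryl iodide, and competing insertion into the dimethylchromene alkene.
   Fallback (known chemistry): trap lithiated 15 as its pinacol boronate and Suzuki–Miyaura couple it with the 3-iodochromone analogue of fragment A (from 6-acetyl-7-hydroxy-2,2-dimethylchromene via the enaminone and I2). Then apply Ru(II)–TsDPEN asymmetric transfer hydrogenation with dynamic kinetic resolution to reach the cis-isoflavan-4-ol, and close the pterocarpan by acid-mediated MOM removal and cyclisation.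

2. **Step 12 (C5 lithiation–iodination next to the prenyl group).** Lateral metalation of the allylic/benzylic CH2 may compete.
   Fallback: iodinate 13 by electrophilic substitution (NIS) before prenylation and carry the prenyl-free iodo-diol through the annulation. Install the prenyl group last at C10 by Pd-catalysed O-(1,1-dimethylallyl)ation of the C9-OH and aromatic Claisen rearrangement; C10 is the only free ortho position.

3. **Step 13 (acidic MOM removal).** The substrate carries a prenyl group between two phenols, an electron-rich aryl iodide and a chromene; acid could cause chroman formation or protodeiodination.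
   Fallback: use SEM ethers in place of MOM from step 7 onward (same directing ability for the lithiations) and remove them with fluoride (TBAF, DMPU, 60 °C) so no acid is needed.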